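**Retrosynthetic overview**
1. Target 24 ⇐ allyl ester diacetate 23 (deallylation, acetylation) ⇐ anti-1,3-diol 22 ⇐ hydroxyl-directed reduction of the ten-membered β-hydroxy enone 21.
2. Ten-membered ring 20 ⇐ five-carbon ring expansion of cyclopentanone β-keto ester 16: the alkenyllithium at C6 adds to the ketone C7, the C7–C1 bond breaks (retro-aldol), and methoxide leaves from C2 to give C1=C2.
3. 16 ⇐ β-keto ester 8 + (Z)-iodoalkenyl acetal 14 (C1–C2 bond); 14 ⇐ 3-bromo-1,1-dimethoxypropane + propyne (carbocupration/iodination fixes the 5Z olefin).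
4. 8 ⇐ Dieckmann closure (C1–C7) of the Evans syn-aldol adduct of a 3-methylbutanoyl imide and methyl 4-oxobutanoate (sets C8 and C9).
5. Ring order: cyclopentanone, then a transient five–seven bicycle (not isolated), then the ten-membered ring.

Assumption: ring atoms are numbered as in the target (C1 bears CO2H, C1=C2, C5(Me)=C6, OAc at C7 and C9, isopropyl at C8), and (S)-4-benzyloxazolidin-2-one is used as a recoverable chiral auxiliary and listed as a reagent.

**Route**

Step 1
Reactants: 1 3-methylbutanoyl chloride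
Product: 2 (4S)-4-benzyl-3-(3-methylbutanoyl)-1,3-oxazolidin-2-one
Conditions: (S)-4-benzyloxazolidin-2-one, n-BuLi, THF, −78 °C; then 1, −78 to 0 °C
Reagents that add atoms: (S)-4-benzyloxazolidin-2-one, O=C1N[C@@H](Cc2ccccc2)CO1
Why: N-acylation of the lithiated oxazolidinone by the acid chloride (nucleophilic acyl substitution), with the stereocentre supplied by the auxiliary.

Step 2
Reactants: 2 (4S)-4-benzyl-3-(3-methylbutanoyl)-1,3-oxazolidin-2-one; 3 methyl 4-oxobutanoate
Product: 5 methyl (4R,5S)-5-[(4S)-4-benzyl-2-oxo-1,3-oxazolidine-3-carbonyl]-4-hydroxy-6-methylheptanoate, via boron enolate 4 (not isolated)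
Conditions: Bu2BOTf, i-Pr2NEt, CH2Cl2, 0 °C; then 3, −78 to 0 °C; MeOH, pH 7 buffer, 30% H2O2
Reagents that add atoms: none
Why: Evans syn-aldol reaction in which the Z-boron enolate reacts through a Zimmerman–Traxler chair on the face left open by the benzyl group, setting C8 (S, isopropyl) and C9 (R, oxygen) of the target in one step.

Step 3
Reactants: 5 methyl (4R,5S)-5-[(4S)-4-benzyl-2-oxo-1,3-oxazolidine-3-carbonyl]-4-hydroxy-6-methylheptanoate
Product: 6 methyl (4R,5S)-5-[(4S)-4-benzyl-2-oxo-1,3-oxazolidine-3-carbonyl]-4-[(tert-butyldimethylsilyl)oxy]-6-methylheptanoate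
Conditions: TBSOTf, 2,6-lutidine, CH2Cl2, 0 °C
Reagents that add atoms: tert-butyldimethylsilyl triflate, CC(C)(C)[Si](C)(C)OS(=O)(=O)C(F)(F)F
Why: Silyl ether formation blocks γ-lactonisation and retro-aldol cleavage of the aldol adduct before base is applied.

Step 4
Reactants: 6 methyl (4R,5S)-5-[(4S)-4-benzyl-2-oxo-1,3-oxazolidine-3-carbonyl]-4-[(tert-butyldimethylsilyl)oxy]-6-methylheptanoate
Product: 7 methyl (3S,4R)-4-[(tert-butyldimethylsilyl)oxy]-2-oxo-3-(propan-2-yl)cyclopentane-1-carboxylate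
Conditions: NaN(SiMe3)2 (2.1 equiv), THF, −78 to 0 °C; aq. NH4Cl
Reagents that add atoms: none
Why: Dieckmann-type intramolecular Claisen condensation in which the unhindered ester enolate (C1) attacks the imide carbonyl (C7) 5-exo-trig and expels the oxazolidinone, the product being held as its β-keto ester enolate so that C8 and C9 keep their trans arrangement.

Step 5
Reactants: 7 methyl (3S,4R)-4-[(tert-butyldimethylsilyl)oxy]-2-oxo-3-(propan-2-yl)cyclopentane-1-carboxylate
Product: 8 allyl (3S,4R)-4-[(tert-butyldimethylsilyl)oxy]-2-oxo-3-(propan-2-yl)cyclopentane-1-carboxylate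
Conditions: allyl alcohol (10 equiv), 4-(dimethylamino)pyridine (0.3 equiv), 4 Å molecular sieves, toluene, 100 °C
Reagents that add atoms: prop-2-en-1-ol, C=CCO
Why: Transesterification of a β-keto ester (acyl-ketene/acyl-pyridinium pathway) installs an ester that can be removed at the end without touching acetates.

Step 6
Reactants: 9 3-bromo-1,1-dimethoxypropane; 10 propyne
Product: 14 (4Z)-5-iodo-1,1-dimethoxy-4-methylpent-4-ene, via Grignard reagent 11 (not isolated), via alkylcopper 12 (not isolated), via alkenylcopper 13 (not isolated)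
Conditions: Mg, Et2O–THF, 20 °C; CuBr·SMe2, Et2O–Me2S, −45 °C; propyne, −25 °C; I2, −45 to 0 °C
Reagents that add atoms: iodine, II
Why: Normant carbocupration adds the alkyl group and copper syn across propyne with copper on the terminal carbon, and iodinolysis with retention gives the Z vinyl iodide that later becomes the 5Z ring olefin.

Step 7
Reactants: 8 allyl (3S,4R)-4-[(tert-butyldimethylsilyl)oxy]-2-oxo-3-(propan-2-yl)cyclopentane-1-carboxylate; 14 (4Z)-5-iodo-1,1-dimethoxy-4-methylpent-4-ene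
Product: 16 allyl (3S,4R)-4-[(tert-butyldimethylsilyl)oxy]-1-[(4Z)-5-iodo-1-methoxy-4-methylpent-4-en-1-yl]-2-oxo-3-(propan-2-yl)cyclopentane-1-carboxylate, via silyl enol ether 15 (not isolated)
Conditions: TMSOTf (1.2 equiv), Et3N (1.3 equiv), CH2Cl2, 0 °C; then 14, TMSOTf (0.3 equiv), −78 to −30 °C
Reagents that add atoms: none
Why: Mukaiyama-type addition of the β-keto ester silyl enol ether to the acetal-derived oxocarbenium ion forms the C1–C2 bond; the two new centres form as a mixture, which does not matter because both become sp2 in step 8.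

Step 8
Reactants: 16 allyl (3S,4R)-4-[(tert-butyldimethylsilyl)oxy]-1-[(4Z)-5-iodo-1-methoxy-4-methylpent-4-en-1-yl]-2-oxo-3-(propan-2-yl)cyclopentane-1-carboxylate
Product: 20 allyl (1E,5Z,8S,9R)-9-[(tert-butyldimethylsilyl)oxy]-5-methyl-7-oxo-8-(propan-2-yl)cyclodeca-1,5-diene-1-carboxylate, via alkenyllithium 17 (not isolated), via hydroazulene lithium alkoxide 18 (not isolated), via lithium ester enolate 19 (not isolated)
Conditions: t-BuLi (2.1 equiv), THF–Et2O (1:1), −100 °C, 15 min; DMPU (4 equiv), −78 to 0 °C; aq. NH4Cl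
Reagents that add atoms: none
Why: Proposed new method: iodine–lithium exchange (faster than carbonyl attack at −100 °C) gives the Z alkenyllithium 17, which adds 7-exo-trig to the cyclopentanone carbonyl (C6–C7 bond), the congested tertiary aldolate 18 then breaks the C7–C1 bond by retro-aldol to release ester enolate 19 inside a ten-membered ring, and 19 expels the β-methoxide from C2 (E1cB), which makes the sequence irreversible and gives the conjugated 1E (ring-cis, tiglate-type) enoate beside the 5Z olefin inherited from 14 while C8 and C9 are untouched; the closest known reaction types are the Grob/Wharton fragmentation of bicyclic 1,3-diol derivatives and the acyl-alkylation ring expansion of β-keto esters by aryne or aryl-anion insertion.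

Step 9
Reactants: 20 allyl (1E,5Z,8S,9R)-9-[(tert-butyldimethylsilyl)oxy]-5-methyl-7-oxo-8-(propan-2-yl)cyclodeca-1,5-diene-1-carboxylate
Product: 21 allyl (1E,5Z,8S,9R)-9-hydroxy-5-methyl-7-oxo-8-(propan-2-yl)cyclodeca-1,5-diene-1-carboxylate
Conditions: HF·pyridine, pyridine, THF, 0 to 20 °C
Reagents that add atoms: none
Why: Buffered fluoride desilylation frees the C9 hydroxyl under non-basic conditions, so the β-hydroxy ketone neither undergoes retro-aldol cleavage nor epimerises at C8.

Step 10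
Reactants: 21 allyl (1E,5Z,8S,9R)-9-hydroxy-5-methyl-7-oxo-8-(propan-2-yl)cyclodeca-1,5-diene-1-carboxylate
Product: 22 allyl (1E,5Z,7R,8S,9R)-7,9-dihydroxy-5-methyl-8-(propan-2-yl)cyclodeca-1,5-diene-1-carboxylate
Conditions: Me4NBH(OAc)3 (5 equiv), MeCN–AcOH (1:1), −30 °C
Reagents that add atoms: none
Why: Evans–Saksena hydroxyl-directed reduction, in which the C9 hydroxyl binds the triacetoxyborohydride and delivers hydride internally to the C7 ketone, gives the 1,3-anti diol and thereby sets C7 as R while leaving the enoate and both olefins alone.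

Step 11
Reactants: 22 allyl (1E,5Z,7R,8S,9R)-7,9-dihydroxy-5-methyl-8-(propan-2-yl)cyclodeca-1,5-diene-1-carboxylate
Product: 23 allyl (1E,5Z,7R,8S,9R)-7,9-bis(acetyloxy)-5-methyl-8-(propan-2-yl)cyclodeca-1,5-diene-1-carboxylate
Conditions: Ac2O, pyridine, 4-(dimethylamino)pyridine (0.1 equiv), CH2Cl2, 20 °C
Reagents that add atoms: acetic anhydride, CC(=O)OC(C)=O
Why: Nucleophile-catalysed acylation of both secondary alcohols with retention at C7 and C9.

Step 12
Reactants: 23 allyl (1E,5Z,7R,8S,9R)-7,9-bis(acetyloxy)-5-methyl-8-(propan-2-yl)cyclodeca-1,5-diene-1-carboxylate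
Product: 24 (1E,5Z,7R,8S,9R)-7,9-bis(acetyloxy)-5-methyl-8-(propan-2-yl)cyclodeca-1,5-diene-1-carboxylic acid
Conditions: Pd(PPh3)4 (5 mol %), morpholine (5 equiv), THF, 20 °C; dilute aq. citric acid
Reagents that add atoms: none
Why: Tsuji–Trost deallylation, in which zerovalent palladium ionises the unhindered allyl ester to a π-allyl complex that morpholine intercepts, frees the acid while the acetates, including the hindered ring allylic acetate at a trisubstituted olefin, are left alone.

**Compound list**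

1 | 3-methylbutanoyl chloride | CC(C)CC(=O)Cl | starting material
2 | (4S)-4-benzyl-3-(3-methylbutanoyl)-1,3-oxazolidin-2-one | CC(C)CC(=O)N1[C@@H](Cc2ccccc2)COC1=O | intermediate
3 | methyl 4-oxobutanoate | COC(=O)CCC=O | starting material
4 | (4S)-4-benzyl-3-[(1Z)-1-(dibutylboranyloxy)-3-methylbut-1-en-1-yl]-1,3-oxazolidin-2-one (Z-boron enolate of 2) | CC(C)/C=C(\OB(CCCC)CCCC)N1[C@@H](Cc2ccccc2)COC1=O | intermediate
5 | methyl (4R,5S)-5-[(4S)-4-benzyl-2-oxo-1,3-oxazolidine-3-carbonyl]-4-hydroxy-6-methylheptanoate | COC(=O)CC[C@@H](O)[C@H](C(C)C)C(=O)N1[C@@H](Cc2ccccc2)COC1=O | intermediate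
6 | methyl (4R,5S)-5-[(4S)-4-benzyl-2-oxo-1,3-oxazolidine-3-carbonyl]-4-[(tert-butyldimethylsilyl)oxy]-6-methylheptanoate | COC(=O)CC[C@@H](O[Si](C)(C)C(C)(C)C)[C@H](C(C)C)C(=O)N1[C@@H](Cc2ccccc2)COC1=O | intermediate
7 | methyl (3S,4R)-4-[(tert-butyldimethylsilyl)oxy]-2-oxo-3-(propan-2-yl)cyclopentane-1-carboxylate (C1 epimers and enol form) | COC(=O)C1C[C@@H](O[Si](C)(C)C(C)(C)C)[C@H](C(C)C)C1=O | intermediate
8 | allyl (3S,4R)-4-[(tert-butyldimethylsilyl)oxy]-2-oxo-3-(propan-2-yl)cyclopentane-1-carboxylate (C1 epimers and enol form) | C=CCOC(=O)C1C[C@@H](O[Si](C)(C)C(C)(C)C)[C@H](C(C)C)C1=O | intermediate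
9 | 3-bromo-1,1-dimethoxypropane | COC(OC)CCBr | starting material
10 | propyne | CC#C | starting material
11 | (3,3-dimethoxypropyl)magnesium bromide | COC(OC)CC[Mg]Br | intermediate
12 | (3,3-dimethoxypropyl)copper (MgBr2·SMe2 complex) | COC(OC)CC[Cu] | intermediate
13 | [(1Z)-5,5-dimethoxy-2-methylpent-1-en-1-yl]copper | COC(OC)CC/C(C)=C\[Cu] | intermediate
14 | (4Z)-5-iodo-1,1-dimethoxy-4-methylpent-4-ene | COC(OC)CC/C(C)=C\I | intermediate
15 | allyl (3S,4R)-4-[(tert-butyldimethylsilyl)oxy]-3-(propan-2-yl)-2-[(trimethylsilyl)oxy]cyclopent-1-ene-1-carboxylate | C=CCOC(=O)C1=C(O[Si](C)(C)C)[C@@H](C(C)C)[C@H](O[Si](C)(C)C(C)(C)C)C1 | intermediate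
16 | allyl (3S,4R)-4-[(tert-butyldimethylsilyl)oxy]-1-[(4Z)-5-iodo-1-methoxy-4-methylpent-4-en-1-yl]-2-oxo-3-(propan-2-yl)cyclopentane-1-carboxylate (epimers at C1 and at the methoxy carbon) | C=CCOC(=O)C1(C(OC)CC/C(C)=C\I)C[C@@H](O[Si](C)(C)C(C)(C)C)[C@H](C(C)C)C1=O | intermediate
17 | allyl (3S,4R)-4-[(tert-butyldimethylsilyl)oxy]-1-[(4Z)-5-lithio-1-methoxy-4-methylpent-4-en-1-yl]-2-oxo-3-(propan-2-yl)cyclopentane-1-carboxylate | C=CCOC(=O)C1(C(OC)CC/C(C)=C\[Li])C[C@@H](O[Si](C)(C)C(C)(C)C)[C@H](C(C)C)C1=O | intermediate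
18 | lithium alkoxide of allyl (1S,2R)-2-[(tert-butyldimethylsilyl)oxy]-8a-hydroxy-4-methoxy-7-methyl-1-(propan-2-yl)-1,2,3,4,5,6-hexahydroazulene-3a(8aH)-carboxylate (cis-fused) | C=CCOC(=O)C12C[C@@H](O[Si](C)(C)C(C)(C)C)[C@H](C(C)C)C1(O[Li])C=C(C)CCC2OC | intermediate
19 | lithium enolate of allyl (5Z,8S,9R)-9-[(tert-butyldimethylsilyl)oxy]-2-methoxy-5-methyl-7-oxo-8-(propan-2-yl)cyclodec-5-ene-1-carboxylate | C=CCOC(O[Li])=C1C[C@@H](O[Si](C)(C)C(C)(C)C)[C@H](C(C)C)C(=O)/C=C(C)\CCC1OC | intermediate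
20 | allyl (1E,5Z,8S,9R)-9-[(tert-butyldimethylsilyl)oxy]-5-methyl-7-oxo-8-(propan-2-yl)cyclodeca-1,5-diene-1-carboxylate | O=C1/C=C(/C)CC/C=C(/C(=O)OCC=C)C[C@@H](O[Si](C)(C)C(C)(C)C)[C@@H]1C(C)C | intermediate
21 | allyl (1E,5Z,8S,9R)-9-hydroxy-5-methyl-7-oxo-8-(propan-2-yl)cyclodeca-1,5-diene-1-carboxylate | O=C1/C=C(/C)CC/C=C(/C(=O)OCC=C)C[C@@H](O)[C@@H]1C(C)C | intermediate
22 | allyl (1E,5Z,7R,8S,9R)-7,9-dihydroxy-5-methyl-8-(propan-2-yl)cyclodeca-1,5-diene-1-carboxylate | O[C@@H]1/C=C(/C)CC/C=C(/C(=O)OCC=C)C[C@@H](O)[C@@H]1C(C)C | intermediate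
23 | allyl (1E,5Z,7R,8S,9R)-7,9-bis(acetyloxy)-5-methyl-8-(propan-2-yl)cyclodeca-1,5-diene-1-carboxylate | CC(=O)O[C@@H]1/C=C(/C)CC/C=C(/C(=O)OCC=C)C[C@@H](OC(C)=O)[C@@H]1C(C)C | intermediate
24 | (1E,5Z,7R,8S,9R)-7,9-bis(acetyloxy)-5-methyl-8-(propan-2-yl)cyclodeca-1,5-diene-1-carboxylic acid (CNP0172943.1) | CC(=O)O[C@@H]1/C=C(/C)CC/C=C(/C(=O)O)C[C@@H](OC(C)=O)[C@@H]1C(C)C | target

**Step count and risks**

Total steps: 12. Longest linear sequence: 11 (steps 1–5 and 7–12; step 6 makes the side fragment).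

Steps most likely to fail:

Step 8 (the proposed ring expansion). The alkenyllithium could attack the allyl ester instead of the ketone, or the lithium aldolate could fail to fragment before side reactions set in. The fallback sets out from 16 and comes back at 20 by known reactions; it separates ring closure from fragmentation and replaces the organolithium by a chemoselective organochromium reagent. An intramolecular Nozaki–Hiyama–Kishi addition (CrCl2, NiCl2 cat., DMF–THF, 20 °C) of the vinyl iodide to the ketone gives the isolable cis-fused tertiary alcohol allyl (1S,2R)-2-[(tert-butyldimethylsilyl)oxy]-8a-hydroxy-4-methoxy-7-methyl-1-(propan-2-yl)-1,2,3,4,5,6-hexahydroazulene-3a(8aH)-carboxylate F1. Treating this with KN(SiMe3)2 and 18-crown-6 in THF (−78 to 0 °C) then triggers the alkoxide retro-aldol cleavage and β-elimination of methoxide (a Grob/Wharton-type fragmentation) to give 20.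

Step 7 (quaternary centre next to the isopropyl-bearing carbon). The oxocarbenium ion from the acetal may be too hindered a partner for the tetrasubstituted silyl enol ether. The fallback sets out from 14 and from 8 (through its silyl enol ether 15) and comes back at 16. Acetal 14 is hydrolysed (aq. HCl, THF) to the free aldehyde (4Z)-5-iodo-4-methylpent-4-enal F2. A Mukaiyama aldol addition of 15 to this aldehyde (TiCl4, CH2Cl2, −78 °C) gives allyl (3S,4R)-4-[(tert-butyldimethylsilyl)oxy]-1-[(4Z)-1-hydroxy-5-iodo-4-methylpent-4-en-1-yl]-2-oxo-3-(propan-2-yl)cyclopentane-1-carboxylate F3. O-Methylation of the new hydroxyl (Me3OBF4, 1,8-bis(dimethylamino)naphthalene, CH2Cl2, 20 °C) then gives 16.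

Step 10 (diastereoselective reduction in a ten-membered ring). The chair-like internal hydride delivery may be distorted by the ring, which would erode the anti selectivity. The fallback sets out from 20 and comes back at 22; it reduces the ketone before desilylation under reagent control instead of substrate direction. Corey–Bakshi–Shibata reduction of enone 20 with (R)-1-methyl-3,3-diphenyl-tetrahydro-1H,3H-pyrrolo[1,2-c][1,3,2]oxazaborole (20 mol %) and catecholborane in toluene at −78 °C, with the alkenyl group acting as the large substituent, gives allyl (1E,5Z,7R,8R,9R)-9-[(tert-butyldimethylsilyl)oxy]-7-hydroxy-5-methyl-8-(propan-2-yl)cyclodeca-1,5-diene-1-carboxylate F4 (the C8 descriptor changes only because the silyloxy branch now outranks the hydroxyl branch). Desilylation with HF·pyridine in THF then gives 22.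

**Further compounds**

F1 | step 8 | allyl (1S,2R)-2-[(tert-butyldimethylsilyl)oxy]-8a-hydroxy-4-methoxy-7-methyl-1-(propan-2-yl)-1,2,3,4,5,6-hexahydroazulene-3a(8aH)-carboxylate | C=CCOC(=O)C12C[C@@H](O[Si](C)(C)C(C)(C)C)[C@H](C(C)C)C1(O)C=C(C)CCC2OC
F2 | step 7 | (4Z)-5-iodo-4-methylpent-4-enal | O=CCC/C(C)=C\I
F3 | step 7 | allyl (3S,4R)-4-[(tert-butyldimethylsilyl)oxy]-1-[(4Z)-1-hydroxy-5-iodo-4-methylpent-4-en-1-yl]-2-oxo-3-(propan-2-yl)cyclopentane-1-carboxylate | C=CCOC(=O)C1(C(O)CC/C(C)=C\I)C[C@@H](O[Si](C)(C)C(C)(C)C)[C@H](C(C)C)C1=O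
F4 | step 10 | allyl (1E,5Z,7R,8R,9R)-9-[(tert-butyldimethylsilyl)oxy]-7-hydroxy-5-methyl-8-(propan-2-yl)cyclodeca-1,5-diene-1-carboxylate | O[C@@H]1/C=C(/C)CC/C=C(/C(=O)OCC=C)C[C@@H](O[Si](C)(C)C(C)(C)C)[C@@H]1C(C)C
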